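Locants used throughout: the decalin carries drimane numbering (C1–C10; C11 is the carbon on C9, C12 the methyl on C8). Ring C is C1'–C5' (C1' ylidene carbon, C2' enol carbon, C3' CH, C4' ketone, C5' CHCl). TBS = tert-butyldimethylsilyl, TES = triethylsilyl.

## The problem

The target joins a drimane-type trans-decalin (gem-dimethyl at C4, angular methyl at C10, tertiary carbinol at C8) through one exocyclic trisubstituted alkene, C11=C1', to a five-membered ring C. Ring C is the enol form of a 4-alkylidenecyclopentane-1,3-dione (enol at C2', ketone at C4') with a secondary chloride at C5'. C5, C9 and C10 have the configuration of the sclareol-derived chiral pool, but C8 is the epimer: the hydroxyl is β and axial, cis to the β-oriented C11. The fifth stereocentre, C5', lies across a planar alkene from the decalin and cannot be controlled from there, so it needs a control element inside ring C. The alkene geometry (C9 cis to C2', H11 cis to C5') is a further element and is best fixed by mechanism, since an equilibrating olefination has no reason to prefer it. The fragile groups are the tertiary 8β-alcohol (dehydration in strong acid, retro-aldol cleavage whenever C11 is a carbonyl), the C5' chloride (allylic and α to the C4' ketone, hence prone to ionisation, SN2' attack and epimerisation) and the acidic vinylogous acid; chloride and dione must therefore appear late. The enabling feature is the exocyclic alkene C11=C1' flanked on ring C by the heteroatom-bearing carbon C5'. Once the chloride is traced back to an oxygen, this is the imprint of a syn reductive coupling of an alkyne C11≡C1' with an aldehyde at C5', closing ring C through C1'–C5'.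

## Retrosynthesis

**Unmasking of the vinylogous acid (24 ⇐ 23 ⇐ 22 ⇐ 21).** No skeletal bond is cut. The C2' carbonyl of 24 is traced to the dioxolane of 23, and the C4' ketone of 23 to the carbinol of 22 and its silyl ether 21. The ring is thus never a 1,3-dicarbonyl compound while the C–Cl bond is made or an oxidant is present, which excludes reaction at C3' and keeps C5' from being α to a free ketone until the last two steps. The forward steps must be a fluoride desilylation, a neutral alcohol oxidation and a mild chloride-free hydrolysis.

**C5'–Cl (21 ⇐ 20 ⇐ 19).** The chloride is cut back to the allylic alcohol 20 with inversion, and 20 to its triethylsilyl ether 19. Electrophilic chlorination of the dione would strike C3', so nucleophilic displacement at an oxygenated C5' is the only regiochemically safe option. The precursor 19 carries trans oxygen functions at C4' and C5'. The forward reaction must be a clean SN2 process on a secondary allylic carbinol, without SN2' transposition.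

**C1'–C5', the key cut (19 ⇐ 18).** Cutting the ring bond between the ylidene carbon and the carbinol carbon opens ring C to the acyclic ynal 18. The neighbouring cuts are weaker. Olefination across C11=C1' would have to join a neopentyl-type aldehyde to a ring C nucleophile that prefers to react at C3', and would not control the geometry. A cut at C9–C11 would build a bond to a centre between two quaternary carbons. The C1'–C5' cut removes one ring, the alkene geometry and the C5' stereocentre at once. The forward reaction must add nickel and C5' to the same face of the alkyne and transmit the configuration of C4' to C5'.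

**Oxidation-state adjustments (18 ⇐ 17 ⇐ 16 ⇐ 15).** The aldehyde of 18 is traced to primary alcohol 17 and its bis-silyl ether 16, and the dioxolane of 16 to ynone 15. C5' is carried as a silyl ether rather than an ester so that no second electrophile competes in the fragment union. The ketal removes the electrophilic ynone before nickel chemistry and adds a gem-disubstituted centre that favours ring closure.

**C1'–C2' (15 ⇐ 9 + 13).** The ynone is cut between the alkyne carbon and the carbonyl into terminal alkyne 9 and Weinreb amide 13. This is the most convergent cut of the chain: it joins a six-step and a three-step fragment, and an acetylide acylation that stops at the ketone is reliable.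

**Malate fragment (13 ⇐ 12 ⇐ 11 ⇐ 10).** Amide 13 comes from ester 12, its diol 11 and dimethyl (S)-malate 10. The malate stereocentre becomes C4', the temporary control centre that is oxidised away at the end. The forward sequence has to distinguish the two esters, which a hydroxyl-directed reduction does.

**C11≡C1' (9 ⇐ 7 + 8, 7 ⇐ 6).** The terminal alkyne is cut to aldehyde 7 and the one-carbon donor 8. Aldehyde 7 is the silyl ether of β-hydroxy aldehyde 6, protected so that neither retro-aldol cleavage nor alkoxide chemistry intervenes under base.

**Degradation and C8 epimerisation (6 ⇐ 5 ⇐ 4 ⇐ 2 ⇐ 1).** Aldehyde 6 results from glycol cleavage of triol 5 (cut C11–C12), obtained from hydroxy lactone 4 and thus from 8-epi-sclareolide 2. Lactone 2 is the acid-equilibrated C8 epimer of (+)-sclareolide 1. All four decalin stereocentres therefore come from the chiral pool, with one step to correct C8.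

## Roads not taken

**Alternative 1:** The cut is C9–C10 of ring B. In the forward sense the β-keto ester carbon C9 of the monocyclic enone A1 adds intramolecularly (6-exo-trig Michael addition under base) to C10, the β-carbon of the ring A enone, and gives the trans-decalin dione ester A2.
- Merits: inexpensive terpenoid feedstock, and the quaternary C10 and C9 are formed in one thermodynamically controlled step. A2 keeps a C8 ketone, to which a methyl nucleophile must add from the α face because the β face is blocked by the axial C10 methyl. This gives the 8β-hydroxy/8α-methyl array directly, without an epimerisation, and C11 arrives as an ester with no carbon to degrade. In these two respects it is better than the chosen plan, which spends three steps removing C12 and relies on an acid equilibrium at C8.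
- Weak points: A2 has an extra carbonyl at C2 that must be removed in the presence of the C8 ketone before methyl addition can be chemoselective. The only stereocentre of A1, C5, is the γ-position of the enone and is exposed to vinylogous enolisation under the basic cyclisation conditions. Conjugate addition to a β,β-disubstituted enone is reversible. Ring C would still have to be made in the same way.
- Comparison: the chosen plan sets against this the certainty of four decalin stereocentres bought ready-made and a much shorter path to the alkyne.

**Alternative 2:** The cut is C8–C9 together with O8–C11. The keto acid A3 would be activated at the carboxyl group; a chiral tertiary-amine catalyst forms an ammonium enolate at C9 that adds to the C8 methyl ketone, and the C8 alkoxide closes the β-lactone A4.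
- Merits: ring B and both C8 and C9 are set in one step. A ring-fused β-lactone can only be cis, which is exactly the 8β-oxygen/9β-carbon relationship of the target, so no epimerisation is needed. C11 is at the acid level, so reduction and reoxidation would converge on aldehyde 6 without any degradation. On stereochemical logic at C8/C9 this road is superior.
- Weak points: A3 has vicinal stereocentres at C5 and quaternary C10 and needs its own asymmetric synthesis. The enolate carbon C9 is neopentyl and must attack a ketone, and the facial preference of the existing centres must match the catalyst. The strained lactone limits later conditions.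
- Comparison: the chosen plan reaches 6 from commercial material in four steps, which the preparation of A3 alone cannot match.

**Alternative 3:** The cuts are C5–C10 and C8–C9. The acyclic trienimide A5 would cyclise in an intramolecular Diels–Alder reaction under a chiral bis(oxazoline) complex of Cu(SbF6)2 (divalent copper) to the trans-fused octalin A6, closing rings A and B together.
- Merits: two rings and four stereocentres from an acyclic precursor in one catalytic enantioselective step, access to either enantiomer and to analogues, and an oxygen already at C8. As a general entry it is better than a chiral-pool route.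
- Weak points: the dienophile carbon C10 is β,β-disubstituted and the diene terminus C5 is flanked by quaternary C4, so both ends of the new C5–C10 bond are congested, outside the comfortable scope of two-point-binding Lewis acid catalysis. A5 needs a geometrically pure trisubstituted (E)-enoyl unit and an (E,E)-silyloxydiene. A6 lacks the C8 methyl group, so desilylation, oxidation, methyl addition, hydrogenation of C6=C7 and conversion of the imide to the aldehyde are needed before the stage of 6 is reached.
- Comparison: the chosen plan sets against it that the natural configuration is the one required and that the decalin costs one corrective step.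

Key step: step 14

Assumption 1: the C11 configuration of 4 and 5 is left unassigned, because this centre becomes the sp2 aldehyde carbon in step 4.
Assumption 2: ring C of 24 is a tautomeric vinylogous acid written as its C2' enol; the final hydrolysis is expected to deliver this compound as its equilibrium tautomer mixture.

## Route

Step 1
Reactants: 1 (+)-sclareolide
Product: 2 8-epi-sclareolide (cis-fused γ-lactone, C8–O β, C12 methyl α)
Conditions: conc. H2SO4, HCO2H, 23 °C
Reagents that add atoms: none
Why: Acid-mediated lactone epimerisation: protonation ionises the tertiary C8–O bond and the C8 cation recloses on the carboxyl group from the β face to the thermodynamically preferred cis-fused γ-lactone; C5, C9 and C10 are untouched, so the 8β-O/9β-C arrangement of the target is set here.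

Step 2
Reactants: 2 8-epi-sclareolide
Product: 4 11-hydroxy-8-epi-sclareolide (C11 configuration unassigned), via potassium lactone enolate 3 (not isolated)
Conditions: KN(SiMe3)2, THF, −78 °C; then 2-(phenylsulfonyl)-3-phenyloxaziridine, −78 °C; aq. NH4Cl
Reagents that add atoms: 2-(phenylsulfonyl)-3-phenyloxaziridine, O=S(=O)(c1ccccc1)N1OC1c1ccccc1
Why: Enolate hydroxylation with an N-sulfonyloxaziridine: the C11 enolate attacks the oxaziridine oxygen; the C11 configuration is irrelevant because step 4 turns C11 into the aldehyde carbon.

Step 3
Reactants: 4 11-hydroxy-8-epi-sclareolide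
Product: 5 13,14,15,16-tetranor-8-epi-labdane-8β,11,12-triol (C11 configuration unassigned)
Conditions: LiAlH4, THF, 0 °C → reflux
Reagents that add atoms: none
Why: Hydride reduction of the lactone gives the C8 and C12 hydroxyls and leaves the C11 hydroxyl, so the 11,12-glycol needed for cleavage is in place; no stereocentre is touched.

Step 4
Reactants: 5 tetranor-8-epi-labdane-8β,11,12-triol
Product: 6 8β-hydroxydriman-11-al (8α-methyl, 9β-formyl)
Conditions: NaIO4, THF/H2O, 23 °C
Reagents that add atoms: none
Why: Periodate glycol cleavage (Malaprade reaction) cuts C11–C12 only, since the C8 and C11 hydroxyls are 1,3-related; the neutral medium avoids retro-aldol cleavage and dehydration of the β-hydroxy aldehyde.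

Step 5
Reactants: 6 8β-hydroxydriman-11-al
Product: 7 8β-(triethylsilyloxy)driman-11-al
Conditions: Et3SiOTf, 2,6-lutidine, CH2Cl2, −78 → 0 °C
Reagents that add atoms: triethylsilyl trifluoromethanesulfonate, CC[Si](CC)(CC)OS(=O)(=O)C(F)(F)F
Why: Silyl triflate silylation of the hindered axial tertiary alcohol; at low temperature O-silylation is much faster than enol silylation of the α-branched aldehyde, and the ether blocks retro-aldol and alkoxide chemistry in steps 6, 10 and 11.

Step 6
Reactants: 7 8β-(triethylsilyloxy)driman-11-al; 8 dimethyl (1-diazo-2-oxopropyl)phosphonate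
Product: 9 9β-ethynyl-8β-(triethylsilyloxy)-11-nordrimane (the ethynyl carbons are C11 and C1')
Conditions: K2CO3, MeOH, 0 → 23 °C
Reagents that add atoms: none
Why: Ohira–Bestmann (Seyferth–Gilbert) homologation: methoxide cleaves the acetyl group of 8, the diazomethylphosphonate anion adds to the aldehyde, Horner–Wadsworth–Emmons-type elimination and loss of N2 give an alkylidene carbene, and 1,2-hydrogen shift gives the terminal alkyne; the C9–H lies between two quaternary carbons, so enolisation should be slow at this temperature.

Step 7
Reactants: 10 dimethyl (S)-malate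
Product: 11 methyl (S)-3,4-dihydroxybutanoate
Conditions: BH3·SMe2, NaBH4 (5 mol %), THF, 23 °C; then MeOH
Reagents that add atoms: none
Why: Hydroxyl-directed borane reduction: the alkoxyborane formed at the hydroxyl delivers hydride through a five-membered chelate to the adjacent ester only, leaving the distal ester; the stereocentre is not involved.

Step 8
Reactants: 11 methyl (S)-3,4-dihydroxybutanoate
Product: 12 methyl (S)-3,4-bis(tert-butyldimethylsilyloxy)butanoate
Conditions: t-BuMe2SiCl, imidazole, DMF, 23 °C
Reagents that add atoms: tert-butyldimethylsilyl chloride, CC(C)(C)[Si](C)(C)Cl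
Why: Standard bis-silylation of a primary/secondary 1,2-diol; the secondary ether is the later C4' control element and the primary ether the masked C5' aldehyde.

Step 9
Reactants: 12 methyl (S)-3,4-bis(tert-butyldimethylsilyloxy)butanoate
Product: 13 (S)-3,4-bis(tert-butyldimethylsilyloxy)-N-methoxy-N-methylbutanamide
Conditions: MeNH(OMe)·HCl, i-PrMgCl, THF, −20 → 0 °C
Reagents that add atoms: N,O-dimethylhydroxylamine hydrochloride, CNOC.Cl
Why: Weinreb amide formation from an ester with the chloromagnesium amide of N,O-dimethylhydroxylamine, well precedented for β-silyloxy esters without elimination.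

Step 10
Reactants: 9 9β-ethynyl-8β-(triethylsilyloxy)-11-nordrimane; 13 (S)-3,4-bis(tert-butyldimethylsilyloxy)-N-methoxy-N-methylbutanamide
Product: 15 (5S)-5,6-bis(tert-butyldimethylsilyloxy)-1-[8β-(triethylsilyloxy)-11-nordriman-9β-yl]hex-1-yn-3-one, via lithium acetylide 14 (not isolated)
Conditions: n-BuLi, THF, −78 °C; then 13, −78 → 0 °C; aq. NH4Cl
Reagents that add atoms: none
Why: Acylation of a lithium acetylide by a Weinreb amide forms C1'–C2'; the chelated tetrahedral intermediate prevents over-addition and collapses to the ynone on work-up.

Step 11
Reactants: 15 ynone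
Product: 16 (S)-2-[2,3-bis(tert-butyldimethylsilyloxy)propyl]-2-{[8β-(triethylsilyloxy)-11-nordriman-9β-yl]ethynyl}-1,3-dioxolane
Conditions: (Me3SiOCH2)2, Me3SiOTf (5 mol %), CH2Cl2, −78 → −20 °C
Reagents that add atoms: 1,2-bis(trimethylsilyloxy)ethane, C[Si](C)(C)OCCO[Si](C)(C)C
Why: Silyl triflate-catalysed ketalisation with the bis-silyl ether of ethylene glycol: under aprotic low-temperature conditions 1,2-addition to the silyloxycarbenium ion outruns conjugate addition to the ynone and β-elimination of the C4' silyloxy group, and formation of hexamethyldisiloxane drives the reaction.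

Step 12
Reactants: 16 dioxolane bis-silyl ether
Product: 17 (2S)-2-(tert-butyldimethylsilyloxy)-4,4-ethylenedioxy-6-[8β-(triethylsilyloxy)-11-nordriman-9β-yl]hex-5-yn-1-ol
Conditions: HF·pyridine, pyridine, THF, 0 °C
Reagents that add atoms: none
Why: Buffered fluoride cleavage removes the unhindered primary silyl ether first; the secondary TBS ether and the axial tertiary TES ether shielded by the C10 methyl are far slower, and the acidic medium precludes 1,2-silyl migration.

Step 13
Reactants: 17 primary alcohol
Product: 18 (2S)-2-(tert-butyldimethylsilyloxy)-4,4-ethylenedioxy-6-[8β-(triethylsilyloxy)-11-nordriman-9β-yl]hex-5-ynal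
Conditions: Dess–Martin periodinane, NaHCO3, CH2Cl2, 0 → 23 °C
Reagents that add atoms: none
Why: Dess–Martin oxidation under buffered non-basic conditions gives the α-silyloxy aldehyde without epimerising C4'; the aldehyde is used directly.

Step 14
Reactants: 18 ynal
Product: 19 Z-alkylidenecyclopentane with ring C closed: C2' dioxolane, (4'S)-OTBS, (5'S)-OTES (trans), Z-C11=C1', 8β-OTES
Conditions: Ni(C8H12)2 (10 mol %), P(n-Bu)3 (20 mol %), Et3SiH (5 equiv), THF, 23–45 °C
Reagents that add atoms: triethylsilane, CC[SiH](CC)CC
Why: Zerovalent nickel binds the alkyne C11≡C1' and the aldehyde C5'=O of 18 and undergoes oxidative cyclisation to an oxanickelacyclopentene of divalent nickel, forming C1'–C5' together with Ni–C11 and Ni–O bonds. σ-Bond metathesis of the Ni–O bond with Et3SiH gives the O–SiEt3 ether and a vinylnickel hydride, whose reductive elimination forms C11–H and returns zerovalent nickel. The closest known reaction type is the nickel-catalysed reductive cyclisation of ynals with trialkylsilanes to silyl ethers of 2-alkylidenecycloalkanols. Ring C closes in the 5-exo-dig mode with C11 exocyclic; the endo mode is excluded because syn addition would place a trans alkene in a six-membered ring. Nickel and C5' add to the same face of the alkyne, so H11 ends cis to C5' and C9 cis to C2', which is the Z alkene of 19 and the geometry of the target. The new stereocentre C5' is controlled by C4': in the bicyclic transition state the C4' silyloxy group takes the convex position, anti to the C5'–O–Ni bond with the two C–O dipoles opposed, which leads to the trans (4'S,5'S) diether. The step needs cyclisation to outrun direct hydrosilylation of the aldehyde and intermolecular coupling; the gem-disubstituted ketal carbon C2' (Thorpe–Ingold effect) and moderate dilution secure this. No oxygen substituent is β to the C–Ni bond, so alkoxide elimination is not available.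

Step 15
Reactants: 19 cyclised bis-silyl ether
Product: 20 (4'S,5'S)-allylic alcohol: C5'–OH free, C4'–OTBS, C2' dioxolane, 8β-OTES
Conditions: HF·pyridine, pyridine, THF, 0 °C
Reagents that add atoms: none
Why: Fluoride cleavage of the secondary allylic TES ether is much faster than that of the secondary TBS ether or the hindered tertiary TES ether at C8; the buffered medium spares the allylic ketal.

Step 16
Reactants: 20 allylic alcohol
Product: 21 (4'S,5'R)-allylic chloride: C5'–Cl cis to C4'–OTBS, C2' dioxolane, 8β-OTES
Conditions: PPh3, Cl3CC(O)CCl3, CH2Cl2, 0 °C
Reagents that add atoms: hexachloroacetone, ClC(Cl)(Cl)C(=O)C(Cl)(Cl)Cl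
Why: Appel-type deoxychlorination with hexachloroacetone as the chlorine source: the alkoxyphosphonium ion is displaced by chloride at C5' in an SN2 step with inversion, (5'S)-OH to (5'R)-Cl; SN2' attack at C11 is disfavoured because C11 is shielded by C9 between two quaternary carbons, and displacement cis to a vicinal substituent on a five-membered ring is routine in nucleoside chemistry.

Step 17
Reactants: 21 allylic chloride
Product: 22 chloro diol: (4'S)-OH, (5'R)-Cl, C2' dioxolane, 8β-OH
Conditions: HF·pyridine (excess), THF, 0 → 23 °C
Reagents that add atoms: none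
Why: Fluoride cleavage of the remaining TBS and TES ethers; the chlorohydrin is cis, so the C4' hydroxyl cannot displace chloride to an epoxide, and the non-aqueous acidic medium leaves the ketal and the chloride intact.

Step 18
Reactants: 22 chloro diol
Product: 23 (5'R)-α-chloro ketone: C4' ketone, C2' dioxolane, 8β-OH
Conditions: Dess–Martin periodinane, NaHCO3, CH2Cl2, 0 °C
Reagents that add atoms: none
Why: Dess–Martin oxidation of the secondary alcohol in the presence of the tertiary one; with C2' still a ketal the product is not a 1,3-dicarbonyl compound, so over-oxidation at C3' cannot occur, and the buffered neutral medium limits enolisation towards C5'.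

Step 19
Reactants: 23 α-chloro ketone
Product: 24 CNP0279879.2 (target)
Conditions: TsOH·H2O (cat.), THF/H2O, 23 °C
Reagents that add atoms: water, O
Why: Acid-catalysed ketal hydrolysis: the allylic dioxolane ionises readily and water gives the C2' carbonyl, which enolises to the vinylogous acid; any 2-hydroxyethyl enol ether formed by β-elimination converges on the same product, a sulfonic acid is used so that no free chloride can exchange at C5', and the conditions are too mild to dehydrate the tertiary alcohol.

## Compound list

1 | (+)-sclareolide | CC1(C)CCC[C@]2(C)[C@@H](CC(=O)O3)[C@@]3(C)CC[C@@H]12 | starting material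
2 | 8-epi-sclareolide (cis-fused lactone, C8–O β) | CC1(C)CCC[C@]2(C)[C@@H](CC(=O)O3)[C@]3(C)CC[C@@H]12 | intermediate
3 | potassium enolate of 2 (not isolated) | CC1(C)CCC[C@]2(C)[C@@H](C=C([O-])O3)[C@]3(C)CC[C@@H]12.[K+] | intermediate
4 | 11-hydroxy-8-epi-sclareolide (C11 unassigned) | CC1(C)CCC[C@]2(C)[C@@H](C(O)C(=O)O3)[C@]3(C)CC[C@@H]12 | intermediate
5 | 13,14,15,16-tetranor-8-epi-labdane-8β,11,12-triol (C11 unassigned) | CC1(C)CCC[C@]2(C)[C@@H](C(O)CO)[C@@](C)(O)CC[C@@H]12 | intermediate
6 | 8β-hydroxydriman-11-al | CC1(C)CCC[C@]2(C)[C@@H](C=O)[C@@](C)(O)CC[C@@H]12 | intermediate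
7 | 8β-(triethylsilyloxy)driman-11-al | CC1(C)CCC[C@]2(C)[C@@H](C=O)[C@@](C)(O[Si](CC)(CC)CC)CC[C@@H]12 | intermediate
8 | dimethyl (1-diazo-2-oxopropyl)phosphonate | COP(=O)(OC)C(=[N+]=[N-])C(C)=O | starting material
9 | 9β-ethynyl-8β-(triethylsilyloxy)-11-nordrimane | CC1(C)CCC[C@]2(C)[C@@H](C#C)[C@@](C)(O[Si](CC)(CC)CC)CC[C@@H]12 | intermediate
10 | dimethyl (S)-malate | COC(=O)C[C@H](O)C(=O)OC | starting material
11 | methyl (S)-3,4-dihydroxybutanoate | COC(=O)C[C@H](O)CO | intermediate
12 | methyl (S)-3,4-bis(tert-butyldimethylsilyloxy)butanoate | COC(=O)C[C@H](O[Si](C)(C)C(C)(C)C)CO[Si](C)(C)C(C)(C)C | intermediate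
13 | (S)-3,4-bis(tert-butyldimethylsilyloxy)-N-methoxy-N-methylbutanamide | CON(C)C(=O)C[C@H](O[Si](C)(C)C(C)(C)C)CO[Si](C)(C)C(C)(C)C | intermediate
14 | lithium acetylide of 9 (not isolated) | CC1(C)CCC[C@]2(C)[C@@H](C#C[Li])[C@@](C)(O[Si](CC)(CC)CC)CC[C@@H]12 | intermediate
15 | (5S)-5,6-bis(tert-butyldimethylsilyloxy)-1-[8β-(triethylsilyloxy)-11-nordriman-9β-yl]hex-1-yn-3-one | CC1(C)CCC[C@]2(C)[C@@H](C#CC(=O)C[C@H](O[Si](C)(C)C(C)(C)C)CO[Si](C)(C)C(C)(C)C)[C@@](C)(O[Si](CC)(CC)CC)CC[C@@H]12 | intermediate
16 | ethylene ketal of 15 (2,2-disubstituted 1,3-dioxolane) | CC1(C)CCC[C@]2(C)[C@@H](C#CC3(OCCO3)C[C@H](O[Si](C)(C)C(C)(C)C)CO[Si](C)(C)C(C)(C)C)[C@@](C)(O[Si](CC)(CC)CC)CC[C@@H]12 | intermediate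
17 | (2S)-2-(tert-butyldimethylsilyloxy)-4,4-ethylenedioxy-6-[8β-(triethylsilyloxy)-11-nordriman-9β-yl]hex-5-yn-1-ol | CC1(C)CCC[C@]2(C)[C@@H](C#CC3(OCCO3)C[C@H](O[Si](C)(C)C(C)(C)C)CO)[C@@](C)(O[Si](CC)(CC)CC)CC[C@@H]12 | intermediate
18 | (2S)-2-(tert-butyldimethylsilyloxy)-4,4-ethylenedioxy-6-[8β-(triethylsilyloxy)-11-nordriman-9β-yl]hex-5-ynal | CC1(C)CCC[C@]2(C)[C@@H](C#CC3(OCCO3)C[C@H](O[Si](C)(C)C(C)(C)C)C=O)[C@@](C)(O[Si](CC)(CC)CC)CC[C@@H]12 | intermediate
19 | Z-alkylidenecyclopentane: C2' dioxolane, (4'S)-OTBS, (5'S)-OTES, 8β-OTES | CC1(C)CCC[C@]2(C)[C@@H](/C=C3\C4(OCCO4)C[C@H](O[Si](C)(C)C(C)(C)C)[C@H]3O[Si](CC)(CC)CC)[C@@](C)(O[Si](CC)(CC)CC)CC[C@@H]12 | intermediate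
20 | (4'S,5'S)-allylic alcohol: C5'–OH, C4'–OTBS, C2' dioxolane, 8β-OTES | CC1(C)CCC[C@]2(C)[C@@H](/C=C3\C4(OCCO4)C[C@H](O[Si](C)(C)C(C)(C)C)[C@H]3O)[C@@](C)(O[Si](CC)(CC)CC)CC[C@@H]12 | intermediate
21 | (4'S,5'R)-allylic chloride: C5'–Cl, C4'–OTBS, C2' dioxolane, 8β-OTES | CC1(C)CCC[C@]2(C)[C@@H](/C=C3\C4(OCCO4)C[C@H](O[Si](C)(C)C(C)(C)C)[C@@H]3Cl)[C@@](C)(O[Si](CC)(CC)CC)CC[C@@H]12 | intermediate
22 | chloro diol: (4'S)-OH, (5'R)-Cl, C2' dioxolane, 8β-OH | CC1(C)CCC[C@]2(C)[C@@H](/C=C3\C4(OCCO4)C[C@H](O)[C@@H]3Cl)[C@@](C)(O)CC[C@@H]12 | intermediate
23 | (5'R)-α-chloro ketone: C4' ketone, C2' dioxolane, 8β-OH | CC1(C)CCC[C@]2(C)[C@@H](/C=C3\C4(OCCO4)CC(=O)[C@@H]3Cl)[C@@](C)(O)CC[C@@H]12 | intermediate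
24 | CNP0279879.2 | CC1(C)CCC[C@]2(C)[C@@H](/C=C3\C(O)=CC(=O)[C@@H]3Cl)[C@@](C)(O)CC[C@@H]12 | target

## Step count

Total step count: 19. Longest linear sequence: 16 steps, from (+)-sclareolide (steps 1–6 and 10–19). The malate branch is steps 7–9.

## Least certain steps

**Step 14 (key step).** The most likely failure is poor or reversed facial selectivity at the aldehyde. The 1,2-induction from C4' across a forming five-membered ring rests on a steric and dipolar preference that is substrate-dependent. The alkene geometry, by contrast, is fixed by the metallacycle. Fallback, setting out from 18 and coming back at 20: the closure is accepted with whatever selectivity it shows. The cis-configured (5'R) bis-silyl ether F1 is desilylated at C5' (HF·pyridine, pyridine) to the cis alcohol F2. Mitsunobu inversion with 4-nitrobenzoic acid (PPh3, diisopropyl azodicarboxylate) gives the trans 4-nitrobenzoate F3. Here the carboxylate enters anti to the C4' silyloxy group, the easy direction. Methanolysis (K2CO3, MeOH) then gives 20. The C5' configuration is thus set by a stereospecific displacement instead of by induction.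

**Step 16.** The most likely failure is leakage from the SN2 path. Chloride must enter cis to the C4' silyloxy group, and if collapse of the phosphonium ion pair is slow, ionisation to the allyl cation or SN2' attack can erode the configuration at C5' and the alkene position. Fallback, from 20 back to 21: the alcohol is converted with ClCH2SO2Cl and pyridine into the isolable chloromethanesulfonate F4. This is displaced in a separate step by free chloride (LiCl, DMF, 0 → 23 °C) under conditions that favour a bimolecular path, with the reaction stopped before chloride–chloride exchange can begin.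

**Step 18.** The most likely failure is loss of configuration at C5' by enolisation of the α-chloro β,γ-unsaturated ketone towards the conjugated dienol, together with β-elimination that opens the ketal. Fallback, from 22 back to 24: the order is reversed. The ketal of 22 is hydrolysed first (TsOH·H2O, THF/H2O) to the β-hydroxy enone F5, in which C5' is not α to a carbonyl group. The β-hydroxy ketone is then oxidised with one equivalent of Dess–Martin periodinane directly to 24. The cost is the risk of over-oxidation of the 1,3-dione at C3', which the main route avoids.

**Step 6.** The most likely failure is slow addition to the neopentyl-type aldehyde. Under prolonged exposure to methoxide this leaves room for epimerisation at C9 (the axial 9α-formyl epimer is not clearly less stable) and for β-elimination of the silyloxy group. Fallback, from 7 back to 9: a base-free Corey–Fuchs sequence. CBr4 and PPh3 in CH2Cl2 give the dibromoalkene F6. n-BuLi (2 equiv, THF, −78 °C) then effects bromine–lithium exchange and Fritsch–Buttenberg–Wiechell rearrangement to the acetylide, which is protonated to 9. The same acetylide, 14, can instead be treated directly with 13 to give 15.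

## Further compounds

F1 | step 14 | C5' epimer of 19: cis (4'S,5'R) bis-silyl ether | CC1(C)CCC[C@]2(C)[C@@H](/C=C3\C4(OCCO4)C[C@H](O[Si](C)(C)C(C)(C)C)[C@@H]3O[Si](CC)(CC)CC)[C@@](C)(O[Si](CC)(CC)CC)CC[C@@H]12
F2 | step 14 | C5' epimer of 20: cis (4'S,5'R) allylic alcohol | CC1(C)CCC[C@]2(C)[C@@H](/C=C3\C4(OCCO4)C[C@H](O[Si](C)(C)C(C)(C)C)[C@@H]3O)[C@@](C)(O[Si](CC)(CC)CC)CC[C@@H]12
F3 | step 14 | 4-nitrobenzoate of 20 (trans, 4'S,5'S) | CC1(C)CCC[C@]2(C)[C@@H](/C=C3\C4(OCCO4)C[C@H](O[Si](C)(C)C(C)(C)C)[C@H]3OC(=O)c5ccc(cc5)[N+](=O)[O-])[C@@](C)(O[Si](CC)(CC)CC)CC[C@@H]12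
F4 | step 16 | chloromethanesulfonate of 20 | CC1(C)CCC[C@]2(C)[C@@H](/C=C3\C4(OCCO4)C[C@H](O[Si](C)(C)C(C)(C)C)[C@H]3OS(=O)(=O)CCl)[C@@](C)(O[Si](CC)(CC)CC)CC[C@@H]12
F5 | step 18 | β-hydroxy enone: C2' ketone, (4'S)-OH, (5'R)-Cl, 8β-OH | CC1(C)CCC[C@]2(C)[C@@H](/C=C3\C(=O)C[C@H](O)[C@@H]3Cl)[C@@](C)(O)CC[C@@H]12
F6 | step 6 | 9β-(2,2-dibromovinyl)-8β-(triethylsilyloxy)-11-nordrimane | CC1(C)CCC[C@]2(C)[C@@H](C=C(Br)Br)[C@@](C)(O[Si](CC)(CC)CC)CC[C@@H]12
A1 | alternative 1 | methyl 3-oxo-5-[(1S)-2,6,6-trimethyl-4-oxocyclohex-2-en-1-yl]pentanoate | COC(=O)CC(=O)CC[C@@H]1C(C)=CC(=O)CC1(C)C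
A2 | alternative 1 | methyl 2,8-dioxo-12-nordriman-11-oate (trans-decalin-2,8-dione with C11 ester on C9) | CC1(C)CC(=O)C[C@]2(C)[C@@H](C(=O)OC)C(=O)CC[C@@H]12
A3 | alternative 2 | 2-[(1R,2S)-1,3,3-trimethyl-2-(3-oxobutyl)cyclohexyl]acetic acid | CC(=O)CC[C@H]1C(C)(C)CCC[C@]1(C)CC(=O)O
A4 | alternative 2 | 8β-hydroxydriman-11-oic acid 8,11-β-lactone | CC1(C)CCC[C@]2(C)[C@@H](C(=O)O3)[C@]3(C)CC[C@@H]12
A5 | alternative 3 | 3-[(2E,8E,10E)-11-(tert-butyldimethylsilyloxy)-3,7,7-trimethylundeca-2,8,10-trienoyl]oxazolidin-2-one | O=C1OCCN1C(=O)/C=C(\C)CCCC(C)(C)/C=C/C=C/O[Si](C)(C)C(C)(C)C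
A6 | alternative 3 | trans-fused octalin: 8β-(tert-butyldimethylsilyloxy)-12-nordrim-6-en-11-oyl oxazolidinone | CC1(C)CCC[C@]2(C)[C@@H](C(=O)N3CCOC3=O)[C@@H](O[Si](C)(C)C(C)(C)C)C=C[C@@H]12
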